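**Plan**
- Retrosynthesis cuts, in this order: the two C–C bonds at the methylene between ring A and ring B (formaldehyde as the carbon), the two aryl–CO bonds of the butyryl groups on rings B and C, then ring C itself across C1–C2 and C5–C6.
- Enabling feature: ring C carries three oxygens with different fates (C2–OH, C4–OMe, C6–OH) around C3–Me and the bridge-bearing C1. A 3-methoxycyclobutenone and a siloxyalkyne deliver each oxygen distinct, so the methyl ether needs no selective methylation.
- Forward: the ring B benzyl unit is built from 1,3,5-tris(benzyloxy)benzene as a propargyl arene and oxidised to the siloxyalkyne; the cyclobutenone comes from methylketene and methoxyacetylene; ring C then arises in the benzannulation.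
- Desilylation, hydrogenolysis and double Friedel–Crafts butyrylation give the B–C unit; ring A (butyrylfilicinic acid, from phloroglucinol) is joined last through formaldehyde.
- Stereochemistry: the target is achiral; the racemic sp3 centres of the cyclobutenone, the carbinol and the cascade intermediates are all erased.

Key step: step 7

Remark: the target has no stereocentre and ring A is drawn as one of its equilibrating enol tautomers, all treated as the same compound; 1,3,5-tris(benzyloxy)benzene and HC≡CMgBr (THF solution) are taken as purchased.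

**Route**

Step 1
Reactants: 1 2-chloro-1,1-dimethoxyethane
Product: 3 methoxyacetylene (methoxyethyne), via sodium methoxyacetylide 2 (not isolated)
Conditions: NaNH2 (3 equiv), liq. NH3, −33 °C; then aq NaCl, −70 °C; distilled into cold Et2O and used as a solution
Reagents that add atoms: none
Why: Twofold base-induced elimination (methanol, then hydrogen chloride) from the chloroacetal, driven by formation of the sodium acetylide, is the standard alkoxyacetylene preparation.

Step 2
Reactants: 4 propionyl chloride; 3 methoxyacetylene
Product: 6 rac-3-methoxy-4-methylcyclobut-2-en-1-one, via methylketene 5 (not isolated)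
Conditions: Et3N, Et2O, 0 °C to rt (4 added slowly to 3 and Et3N)
Reagents that add atoms: none
Why: Dehydrochlorination gives methylketene, which is trapped in a ketene–alkoxyacetylene [2+2] cycloaddition in which the nucleophilic CH terminus of the ynol ether bonds to the ketene carbonyl carbon, so methoxy ends at C3 and methyl at C4; the new stereocentre is racemic and vanishes in step 7.

Step 3
Reactants: 7 1,3,5-tris(benzyloxy)benzene
Product: 9 2,4,6-tris(benzyloxy)benzaldehyde, via aryl iminium chloride 8 (not isolated)
Conditions: POCl3, DMF, 0 °C to rt; then aq NaOAc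
Reagents that add atoms: N,N-dimethylformamide, CN(C)C=O; water, O
Why: Vilsmeier–Haack formylation of a trialkoxybenzene whose three free positions are equivalent, with the iminium group deactivating the ring against a second attack.

Step 4
Reactants: 9 2,4,6-tris(benzyloxy)benzaldehyde; 10 ethynylmagnesium bromide
Product: 11 rac-1-[2,4,6-tris(benzyloxy)phenyl]prop-2-yn-1-ol
Conditions: HC≡CMgBr, THF, 0 °C to rt; aq NH4Cl
Reagents that add atoms: none
Why: Grignard addition of the acetylide to the aldehyde gives the racemic carbinol, whose stereocentre is removed in step 5.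

Step 5
Reactants: 11 rac-1-[2,4,6-tris(benzyloxy)phenyl]prop-2-yn-1-ol
Product: 12 1,3,5-tris(benzyloxy)-2-(prop-2-yn-1-yl)benzene
Conditions: Et3SiH (4 equiv), CF3CO2H (2 equiv), CH2Cl2, −40 to 0 °C
Reagents that add atoms: none
Why: Ionic hydrogenation, in which the carbinol ionises easily to a cation stabilised by the three ring oxygens and the silane delivers hydride to the benzylic carbon where the charge resides, so the alkyne is retained.

Step 6
Reactants: 12 1,3,5-tris(benzyloxy)-2-(prop-2-yn-1-yl)benzene
Product: 15 triisopropyl({3-[2,4,6-tris(benzyloxy)phenyl]prop-1-yn-1-yl}oxy)silane, via lithium acetylide 13 (not isolated), via lithium ynolate 14 (not isolated)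
Conditions: n-BuLi, THF, −78 °C; t-BuOOLi (from t-BuOOH and LiN(SiMe3)2), −78 to 0 °C; i-Pr3SiOTf, −78 °C
Reagents that add atoms: tert-butyl hydroperoxide, CC(C)(C)OO; triisopropylsilyl trifluoromethanesulfonate, CC(C)[Si](OS(=O)(=O)C(F)(F)F)(C(C)C)C(C)C
Why: Oxidation of a lithium acetylide with lithium tert-butyl peroxide (attack at the peroxide oxygen with loss of tert-butoxide) gives the ynolate, which the bulky silyl triflate captures at oxygen, the usual route from terminal alkynes to siloxyalkynes.

Step 7
Reactants: 6 rac-3-methoxy-4-methylcyclobut-2-en-1-one; 15 triisopropyl({3-[2,4,6-tris(benzyloxy)phenyl]prop-1-yn-1-yl}oxy)silane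
Product: 20 2-[2,4,6-tris(benzyloxy)benzyl]-5-methoxy-6-methyl-3-(triisopropylsiloxy)phenol, via vinylketene 16 (not isolated), via vinylcyclobutenone 17 (not isolated), via dienylketene 18 (not isolated), via cyclohexadienone 19 (not isolated)
Conditions: 6 (1.5 equiv), PhMe, 80 °C then 110 °C, sealed tube
Reagents that add atoms: none
Why: Heat opens 6 in a four-electron electrocyclic reaction to vinylketene 16, whose ketene C=C adds [2+2] to the electron-rich triple bond of 15 to give vinylcyclobutenone 17; a second four-electron opening gives dienylketene 18, which closes ring C by a thermal disrotatory six-electron electrocyclization (ketene carbon onto the methyl-bearing diene terminus) to cyclohexadienone 19, and enolization delivers phenol 20. The closest known reaction type is the Danheiser benzannulation of cyclobutenones with siloxyalkynes, which gives resorcinol monosilyl ethers. The net new bonds are C1–C2 (ketene carbon to the benzyl-bearing alkyne carbon) and C5–C6 (ketene CH to the siloxy-bearing alkyne carbon), so the ketene carbon becomes C2–OH, the alkyne supplies C1 and C6, and the cyclobutenone supplies C5–H, C4–OMe and C3–Me. No stereocentre survives: the racemic sp3 carbons of 6, 17 and 19 become sp2 on aromatization, and the alkene geometry in 16 and 18 does not matter because the ring openings are reversible and only the cis-dienylketene cyclizes. The step needs one regiochemical outcome in the [2+2] event, and the polarization of the siloxyalkyne secures it: the carbon remote from oxygen is nucleophilic and bonds to the electrophilic ketene carbonyl carbon. Outward rotation of the methyl group when 6 opens should leave hydrogen, not methyl, on the inside of the closing terminus, which keeps the ring closure fast.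

Step 8
Reactants: 20 2-[2,4,6-tris(benzyloxy)benzyl]-5-methoxy-6-methyl-3-(triisopropylsiloxy)phenol
Product: 21 2-[2,4,6-tris(benzyloxy)benzyl]-5-methoxy-4-methylbenzene-1,3-diol
Conditions: Bu4NF, AcOH, THF, 0 °C
Reagents that add atoms: none
Why: Fluoride-induced cleavage of the aryl silyl ether, buffered with acetic acid so that the electron-rich resorcinol is not left as an air-sensitive phenoxide; benzyl and methyl ethers are untouched.

Step 9
Reactants: 21 2-[2,4,6-tris(benzyloxy)benzyl]-5-methoxy-4-methylbenzene-1,3-diol
Product: 22 2-[(2,6-dihydroxy-4-methoxy-3-methylphenyl)methyl]benzene-1,3,5-triol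
Conditions: H2 (1 atm), 10% Pd/C, EtOAc–MeOH, rt; handled under argon and used directly
Reagents that add atoms: none
Why: Catalytic hydrogenolysis of the three benzyl aryl ethers, with the diarylmethane link and the methyl ether inert under these conditions.

Step 10
Reactants: 22 2-[(2,6-dihydroxy-4-methoxy-3-methylphenyl)methyl]benzene-1,3,5-triol; 23 butanoyl chloride
Product: 24 1-{3-[(3-butanoyl-2,4,6-trihydroxyphenyl)methyl]-2,4-dihydroxy-6-methoxy-5-methylphenyl}butan-1-one
Conditions: 23 (2.2 equiv), AlCl3 (7 equiv), PhNO2–CH2Cl2, 0 °C to rt; dilute HCl work-up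
Reagents that add atoms: none
Why: Twofold Friedel–Crafts acylation, in which ring C has a single free carbon (C5, between OMe and OH) and ring B takes one acyl group at either of its two equivalent carbons, after which the chelated ketone deactivates that ring against a second acylation.

Step 11
Reactants: 25 phloroglucinol; 23 butanoyl chloride
Product: 26 1-(2,4,6-trihydroxyphenyl)butan-1-one
Conditions: 23 (1 equiv), AlCl3, PhNO2–CH2Cl2, rt
Reagents that add atoms: none
Why: Friedel–Crafts monoacylation of phloroglucinol, which stops after one acyl group because the hydrogen-bonded ketone deactivates the ring.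

Step 12
Reactants: 26 1-(2,4,6-trihydroxyphenyl)butan-1-one
Product: 27 2-butanoyl-3,5-dihydroxy-6,6-dimethylcyclohexa-2,4-dien-1-one (butyrylfilicinic acid)
Conditions: NaOMe (3 equiv), MeI (2.5 equiv), MeOH, 0 °C to rt
Reagents that add atoms: iodomethane, CI
Why: C-Alkylation of the acylphloroglucinol phenoxide, where the second methyl group enters the same ring carbon and dearomatizes the ring (the known geminal dimethylation that gives acylfilicinic acids); under- and over-methylated products are removed by chromatography.

Step 13
Reactants: 24 1-{3-[(3-butanoyl-2,4,6-trihydroxyphenyl)methyl]-2,4-dihydroxy-6-methoxy-5-methylphenyl}butan-1-one; 27 butyrylfilicinic acid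
Product: 29 filixsaure (target), via methylidene triketone 28 (not isolated)
Conditions: 27 (3 equiv), 37% aq HCHO (2 equiv, added slowly), 1% aq KOH, 0 °C to rt, short reaction time; then dilute HCl
Reagents that add atoms: formaldehyde, C=O
Why: Formaldehyde condensation in dilute alkali, the classical way to methylene-bridged acylphloroglucinols: 27 is hydroxymethylated at its only CH and loses hydroxide to give 28, which the phenoxide of 24 captures at the one free ring B carbon, while the excess of 27 should steer 24 into the cross-product and the symmetrical dimer of 27 is separated.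

**Compound list**

1 | 2-chloro-1,1-dimethoxyethane | COC(CCl)OC | starting material
2 | sodium methoxyacetylide | [Na+].[C-]#COC | intermediate
3 | methoxyacetylene (methoxyethyne) | C#COC | intermediate
4 | propionyl chloride | CCC(=O)Cl | starting material
5 | methylketene | CC=C=O | intermediate
6 | rac-3-methoxy-4-methylcyclobut-2-en-1-one | COC1=CC(=O)C1C | intermediate
7 | 1,3,5-tris(benzyloxy)benzene | c1ccc(COc2cc(OCc3ccccc3)cc(OCc3ccccc3)c2)cc1 | starting material
8 | N,N-dimethyl-[2,4,6-tris(benzyloxy)phenyl]methaniminium chloride | C[N+](C)=Cc1c(OCc2ccccc2)cc(OCc2ccccc2)cc1OCc1ccccc1.[Cl-] | intermediate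
9 | 2,4,6-tris(benzyloxy)benzaldehyde | O=Cc1c(OCc2ccccc2)cc(OCc2ccccc2)cc1OCc1ccccc1 | intermediate
10 | ethynylmagnesium bromide | C#C[Mg]Br | starting material
11 | rac-1-[2,4,6-tris(benzyloxy)phenyl]prop-2-yn-1-ol | C#CC(O)c1c(OCc2ccccc2)cc(OCc2ccccc2)cc1OCc1ccccc1 | intermediate
12 | 1,3,5-tris(benzyloxy)-2-(prop-2-yn-1-yl)benzene | C#CCc1c(OCc2ccccc2)cc(OCc2ccccc2)cc1OCc1ccccc1 | intermediate
13 | lithium acetylide of 12 | [Li]C#CCc1c(OCc2ccccc2)cc(OCc2ccccc2)cc1OCc1ccccc1 | intermediate
14 | lithium 3-[2,4,6-tris(benzyloxy)phenyl]prop-1-yn-1-olate | [Li]OC#CCc1c(OCc2ccccc2)cc(OCc2ccccc2)cc1OCc1ccccc1 | intermediate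
15 | triisopropyl({3-[2,4,6-tris(benzyloxy)phenyl]prop-1-yn-1-yl}oxy)silane | CC(C)[Si](OC#CCc1c(OCc2ccccc2)cc(OCc2ccccc2)cc1OCc1ccccc1)(C(C)C)C(C)C | intermediate
16 | 3-methoxypenta-1,3-dien-1-one (vinylketene, alkene geometry not fixed) | CC=C(OC)C=C=O | intermediate
17 | rac-2-[2,4,6-tris(benzyloxy)benzyl]-4-(1-methoxyprop-1-en-1-yl)-3-(triisopropylsiloxy)cyclobut-2-en-1-one | CC=C(OC)C1C(=O)C(Cc2c(OCc3ccccc3)cc(OCc3ccccc3)cc2OCc2ccccc2)=C1O[Si](C(C)C)(C(C)C)C(C)C | intermediate
18 | 2-[2,4,6-tris(benzyloxy)benzyl]-5-methoxy-3-(triisopropylsiloxy)hepta-1,3,5-trien-1-one (dienylketene) | CC=C(OC)C=C(O[Si](C(C)C)(C(C)C)C(C)C)C(Cc1c(OCc2ccccc2)cc(OCc2ccccc2)cc1OCc1ccccc1)=C=O | intermediate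
19 | rac-2-[2,4,6-tris(benzyloxy)benzyl]-5-methoxy-6-methyl-3-(triisopropylsiloxy)cyclohexa-2,4-dien-1-one | CC1C(=O)C(Cc2c(OCc3ccccc3)cc(OCc3ccccc3)cc2OCc2ccccc2)=C(O[Si](C(C)C)(C(C)C)C(C)C)C=C1OC | intermediate
20 | 2-[2,4,6-tris(benzyloxy)benzyl]-5-methoxy-6-methyl-3-(triisopropylsiloxy)phenol | Cc1c(OC)cc(O[Si](C(C)C)(C(C)C)C(C)C)c(Cc2c(OCc3ccccc3)cc(OCc3ccccc3)cc2OCc2ccccc2)c1O | intermediate
21 | 2-[2,4,6-tris(benzyloxy)benzyl]-5-methoxy-4-methylbenzene-1,3-diol | Cc1c(OC)cc(O)c(Cc2c(OCc3ccccc3)cc(OCc3ccccc3)cc2OCc2ccccc2)c1O | intermediate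
22 | 2-[(2,6-dihydroxy-4-methoxy-3-methylphenyl)methyl]benzene-1,3,5-triol | Cc1c(OC)cc(O)c(Cc2c(O)cc(O)cc2O)c1O | intermediate
23 | butanoyl chloride | CCCC(=O)Cl | starting material
24 | 1-{3-[(3-butanoyl-2,4,6-trihydroxyphenyl)methyl]-2,4-dihydroxy-6-methoxy-5-methylphenyl}butan-1-one | CCCC(=O)c1c(O)c(Cc2c(O)c(C)c(OC)c(C(=O)CCC)c2O)c(O)cc1O | intermediate
25 | phloroglucinol | Oc1cc(O)cc(O)c1 | starting material
26 | 1-(2,4,6-trihydroxyphenyl)butan-1-one | CCCC(=O)c1c(O)cc(O)cc1O | intermediate
27 | 2-butanoyl-3,5-dihydroxy-6,6-dimethylcyclohexa-2,4-dien-1-one (butyrylfilicinic acid) | CCCC(=O)C1=C(O)C=C(O)C(C)(C)C1=O | intermediate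
28 | 2-butanoyl-3-hydroxy-4,4-dimethyl-6-methylidenecyclohex-2-ene-1,5-dione | CCCC(=O)C1=C(O)C(C)(C)C(=O)C(=C)C1=O | intermediate
29 | filixsaure: 2-butanoyl-4-({3-butanoyl-5-[(3-butanoyl-2,6-dihydroxy-4-methoxy-5-methylphenyl)methyl]-2,4,6-trihydroxyphenyl}methyl)-3,5-dihydroxy-6,6-dimethylcyclohexa-2,4-dien-1-one | CCCC(=O)C1=C(O)C(Cc2c(O)c(Cc3c(O)c(C)c(OC)c(C(=O)CCC)c3O)c(O)c(C(=O)CCC)c2O)=C(O)C(C)(C)C1=O | target

**Count**

Total steps: 13. Longest linear sequence: 9 steps (steps 3, 4, 5, 6, 7, 8, 9, 10, 13).

**Steps most likely to fail**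

Step 7. The monosubstituted vinylketene may be drained by dimerization, or by acylating the phenol as it forms, before it meets the alkyne. A substituted closing terminus may also slow ring closure, so that at the temperature then needed the siloxyalkyne rearranges by silyl shift to a silylketene. The fallback sets out from 6 (with 15 unchanged) and comes back to the route at 21. Dilute aqueous HCl in THF would hydrolyse 6 to 3-hydroxy-2-methylcyclobut-2-en-1-one F1, the enol of 2-methylcyclobutane-1,3-dione. Me3SiCHN2 in MeOH–PhMe would O-methylate this symmetrical enol to the single ether 3-methoxy-2-methylcyclobut-2-en-1-one F2. Heating F2 with 15 would run the same cascade through a disubstituted ketene, which dimerizes more slowly, and an unsubstituted closing terminus. The product would be the regioisomeric silyl ether 2-[2,4,6-tris(benzyloxy)benzyl]-5-methoxy-4-methyl-3-(triisopropylsiloxy)phenol F3. The two ring C oxygens that flank the bridge become equivalent once the silyl group is gone, so Bu4NF/AcOH would convert F3 into 21.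

Step 10. Acylation may go to oxygen or twice onto ring B, the methyl ether next to the new ketone may be lost through the chelated aluminium complex, and the electron-rich diarylmethane may fragment at the bridge under AlCl3. The fallback sets out from 22 and comes back at 24. A Houben–Hoesch reaction with butyronitrile, ZnCl2 and HCl gas in Et2O at 0 °C would give the bis(ketiminium) dichloride of 24 F4, which should precipitate. Each ring accepts only one iminium group, oxygen is not acylated and no strong oxophilic Lewis acid touches the methyl ether. Hydrolysis of F4 in hot water would then give 24.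

Step 13. Methylene transfer may be unselective: 27 may condense with itself, 24 may condense with itself, and aryl units may exchange across the bridges in alkali, all of which lower the share of the cross-product. The fallback sets out from 27 and comes back at 29. A Mannich reaction of 27 with CH2=NMe2+ I− in CH2Cl2 would give 2-butanoyl-4-[(dimethylamino)methyl]-3,5-dihydroxy-6,6-dimethylcyclohexa-2,4-dien-1-one F5. Heated with 24 in dioxane, F5 would lose dimethylamine to give 28 with neither free 27 nor free formaldehyde present, and the single free ring B carbon of 24 would add to 28 to give 29.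

**Further compounds**

F1 | step 7 | 3-hydroxy-2-methylcyclobut-2-en-1-one (enol of 2-methylcyclobutane-1,3-dione) | CC1=C(O)CC1=O
F2 | step 7 | 3-methoxy-2-methylcyclobut-2-en-1-one | COC1=C(C)C(=O)C1
F3 | step 7 | 2-[2,4,6-tris(benzyloxy)benzyl]-5-methoxy-4-methyl-3-(triisopropylsiloxy)phenol | COc1cc(O)c(Cc2c(OCc3ccccc3)cc(OCc3ccccc3)cc2OCc2ccccc2)c(O[Si](C(C)C)(C(C)C)C(C)C)c1C
F4 | step 10 | 1-{3-[(3-butanimidoyl-2,4,6-trihydroxyphenyl)methyl]-2,4-dihydroxy-6-methoxy-5-methylphenyl}butan-1-imine dihydrochloride (bis(ketiminium) dichloride of 24) | CCCC(=[NH2+])c1c(O)c(Cc2c(O)c(C)c(OC)c(C(=[NH2+])CCC)c2O)c(O)cc1O.[Cl-].[Cl-]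
F5 | step 13 | 2-butanoyl-4-[(dimethylamino)methyl]-3,5-dihydroxy-6,6-dimethylcyclohexa-2,4-dien-1-one | CCCC(=O)C1=C(O)C(CN(C)C)=C(O)C(C)(C)C1=O
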